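(All runs were computed on assumed constants, and the scatter is random.)

- A falling starting material is easily mistaken for target being made: by 50.0 min the teal run holds 0.5% of its starting material but 16.1% of target. Teal and amber also lose starting material at much the same pace, reading 19.9% and 20.0% at 15.0 min, although teal has twice the catalyst, so most of this loss does not pass through the catalyst.

| flask | starting material | reagent | free catalyst | temperature | remark | time |
|---|---|---|---|---|---|---|
| teal | 0.010 M | 6 mM | 1 mM | 25 °C | run made earlier |  |
| amber | 0.010 M | 6 mM | 0.50 mM | 25 °C | run made earlier |  |
| beta | 0.010 M | 6.00 mM (fed, over 1.0 h) | 1.0 mM | 25 °C | all else is in the flask from the start; the feed brings no volume worth counting | 80 min |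
| gamma | 0.010 M (in portions, 5, over 1.0 h) | 6.00 mM | 1.0 mM | 25 °C | first portion at the start, last at 1.0 h | 80 min |
| alpha | 0.010 M | 6.00 mM (fed, over 1.0 h) | 1.0 mM |  | the addition at −5 °C, then warmed to 25 °C; the feed brings no volume worth counting | 80 min |
| epsilon | 0.010 M | 6.00 mM | 1.0 mM | 25 °C | everything together at the start | 80 min |

- teal (time / min: target / %, starting material / %): 3.00: 0.9, 54.6; 10.0: 2.6, 27.9; 15.0: 3.7, 19.9; 25.0: 6.8, 9.9; 40.0: 14.0, 4.6; 50.0: 16.1, 0.5
- amber (time / min: target / %, starting material / %): 1.00: 0, 78.5; 3.00: 0, 57.1; 6.00: 0, 40.0; 8.00: 0.4, 35.0; 12.0: 0, 24.8; 15.0: 3.7, 20.0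

(standard deviation of a reading: 1 percentage point)

- what was read earlier has a scatter of 1 percentage point, one standard deviation
- the earlier runs do not show what temperature does; that part of a forecast is a guess

- the best flask by amount of target, in percent of the starting material charged; "all alike" if 1.5 percentage points covers them all (beta / gamma / alpha / epsilon / all alike)
- amount of target at the end, in percent of the starting material charged, beta
- amount of target at the end, in percent of the starting material charged, gamma
- amount of target at the end, in percent of the starting material charged, alpha
- amount of target at the end, in percent of the starting material charged, epsilon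

- Target is better counted in turnovers. Teal at 40.0 min gives 0.0350 min⁻¹ for the turnover rate (the turnover frequency), the target formed per catalyst charged per unit time. The amber readings, 0% at 12.0 min and 3.7% at 15.0 min, are too scattered to test whether this rate holds per catalyst, so that is assumed here.
- The catalyst charge equals 10.0% of the starting material, and each turnover is worth that much target. The first way, the clock, multiplies turnover rate, time and this share, which gives 28.0% for epsilon.
- The second way counts supply. Epsilon has the recipe of teal, so when its starting material is nearly gone, at 50.0 min, it should hold about 16.1% of target. If each catalyst then finishes one waiting load, the total is 26.1%. This lands 1.9 percentage points from the clock, but both ways rest on teal readings, the clock runs on past 50.0 min, and the supply count assumes a load that is finished, so the two give a rough level for epsilon and no measure of accuracy.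
- For beta the two ways part. The clock still says 28.0%, but it assumes starting material and reagent throughout. The feed averages half its charge over the hour, and if turnover follows the reagent, the supply count gives 18.1%. The clock is the one that cheats here, as its rate was read in teal, where the whole reagent charge stood from the start.
- In gamma the last portion enters 20.0 min before the end, and teal still held 9.9% after 25.0 min, so the clock stands at 28.0%. For alpha, where the effect of temperature is a guess, counting the cold hour as no turnover leaves 7.00% from the warm minutes.
- The forecast chose gamma, with 24% for beta, 28% for gamma, 10% for alpha and 26% for epsilon, and it sets beta higher than the supply count, saying “Beta keeps it high with a lagging pool, so slightly less”.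
- The flask gamma gives the most target: beta 16.4%, gamma 26.5%, alpha 7.20%, epsilon 23.7%. At 80.0 min beta holds 0% of its starting material and 56.7% of its catalyst free, against 2.17% free in gamma. The target of beta amounts to 1.64 turnovers, which at the turnover rate fill 46.9 min of the 80 min.

    starting material + free catalyst → catalyst intermediate A (k = 22.0 M⁻¹ s⁻¹, Ea = 43.0 kJ mol⁻¹)
    reagent + catalyst intermediate A ⇌ catalyst intermediate B (K = 1400 M⁻¹, k = 0.200 M⁻¹ s⁻¹, Ea = 48.0 kJ mol⁻¹, ΔH = 6.00 kJ mol⁻¹)
    catalyst intermediate B ⇌ by-product + catalyst intermediate C (K = 0.500 M, k = 0.00560 s⁻¹, Ea = 80.0 kJ mol⁻¹, ΔH = −47.0 kJ mol⁻¹)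
    catalyst intermediate C ⇌ catalyst intermediate D (K = 3.10, k = 0.210 s⁻¹, Ea = 66.0 kJ mol⁻¹, ΔH = −22.0 kJ mol⁻¹)
    catalyst intermediate D → free catalyst + target (k = 0.00430 s⁻¹, Ea = 88.0 kJ mol⁻¹)
    2 starting material → self-condensation product (k = 0.190 M⁻¹ s⁻¹, Ea = 47.0 kJ mol⁻¹)
    (constants at 25 °C)

- A neighbour flask is gamma with 4.0 × 10⁻⁴ M of free catalyst, so the turnover rate over 80 min gives 11.2% of target. The computed flask gives 12.0%.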